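**Assumption:** farnesane numbering is used in the discussion (C1–C11 are the ring carbons in biosynthetic order, C10 is the carbinol carbon). The presumed biosynthesis is the cyclase-type 1,11-closure of a farnesyl chain (C10=C11 π-bond onto electrophilic C1) to the γ-humulene skeleton. 2-Methylbut-1-en-3-yne and 4-acetoxy-3-methoxybenzoic acid are taken as catalogue chemicals. The target's stereocentre is (R).

**Retrosynthetic overview**
1. Target 19 ⇒ (R)-alcohol 16 + O-acetylvanillic acid 17 (Steglich ester; the phenol acetate is removed in the same flask).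
2. 16 ⇒ macrocyclic dienone 14 (CBS reduction sets the only stereocentre, C10).
3. 14 ⇒ open-chain C15 iodo-ketone 12. The single 11-membered ring is closed by the C1–C11 bond with cyclase polarity (C10 enolate π-bond onto electrophilic C1). C1 is a Pd(II)-alkenyl, so the (E)-1,3(15)-diene of the γ-humulene type comes out directly.
4. 12 ⇒ 3-methylbutan-2-one 10 + allylic bromide 9 (C8–C9 enolate alkylation); 9 ⇒ enyne 5 (hydrozirconation/iodination, SeO2, Appel) ⇒ enyne 1 + prenyl bromide 2.
5. Ring order: one ring only, formed in step 6.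

**Route**

Step 1
Reactants: 1 2-methylbut-1-en-3-yne; 2 prenyl bromide (1-bromo-3-methylbut-2-ene)
Product: 5 7-methyl-3-methylideneoct-6-en-1-yne, via dimetalated enyne 3 (not isolated), via lithium acetylide 4 (not isolated)
Conditions: n-BuLi (2.0 equiv), KOt-Bu (1.0 equiv), THF–hexane, −78 → −20 °C; then 2, −78 °C → rt; H2O
Reagents that add atoms: none
Why: Lochmann–Schlosser dimetalation (acetylenic C–H and allylic CH3) gives a symmetric 2-ethynylallyl dianion whose much more nucleophilic allyl terminus is alkylated (SN2) by the primary allylic bromide, the acetylide being re-protonated on work-up; no stereocentre.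

Step 2
Reactants: 5 7-methyl-3-methylideneoct-6-en-1-yne
Product: 7 (1E)-1-iodo-7-methyl-3-methylideneocta-1,6-diene, via dienylzirconocene chloride 6 (not isolated)
Conditions: Cp2Zr(H)Cl (1.2 equiv), THF, rt, 1 h; then I2 (1.2 equiv), 0 °C
Reagents that add atoms: iodine, II
Why: Schwartz hydrozirconation of the terminal alkyne is syn with Zr on the terminal carbon and iodinolysis goes with retention, fixing the (E)-dienyl iodide; the 1,1-di- and trisubstituted alkenes do not react.

Step 3
Reactants: 7 (1E)-1-iodo-7-methyl-3-methylideneocta-1,6-diene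
Product: 8 (2E,7E)-8-iodo-2-methyl-6-methylideneocta-2,7-dien-1-ol
Conditions: SeO2 (0.3 equiv), t-BuOOH (3 equiv), CH2Cl2, 0 °C → rt
Reagents that add atoms: tert-butyl hydroperoxide (terminal oxidant, O source), CC(C)(C)OO; selenium dioxide (catalytic O-transfer agent), O=[Se]=O
Why: Sharpless catalytic SeO2 allylic oxidation (ene reaction then [2,3]-shift) hydroxylates the (E)-methyl of the electron-rich trisubstituted alkene, giving the (E)-allylic alcohol; the vinyl iodide and the less nucleophilic 1,1-disubstituted alkene are left alone.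

Step 4
Reactants: 8 (2E,7E)-8-iodo-2-methyl-6-methylideneocta-2,7-dien-1-ol
Product: 9 (1E,6E)-8-bromo-1-iodo-7-methyl-3-methylideneocta-1,6-diene
Conditions: CBr4 (1.3 equiv), PPh3 (1.3 equiv), CH2Cl2, −20 → 0 °C
Reagents that add atoms: carbon tetrabromide, BrC(Br)(Br)Br
Why: Appel bromination converts the primary allylic alcohol by SN2 without allylic shift or loss of alkene geometry.

Step 5
Reactants: 10 3-methylbutan-2-one; 9 (1E,6E)-8-bromo-1-iodo-7-methyl-3-methylideneocta-1,6-diene
Product: 12 (6E,11E)-12-iodo-2,6-dimethyl-10-methylidenedodeca-6,11-dien-3-one, via lithium enolate 11 (not isolated)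
Conditions: LDA (2.5 equiv), 10 (2.6 equiv), THF, −78 °C; then 9 (1 equiv), DMPU, −78 → −30 °C
Reagents that add atoms: none
Why: Kinetic deprotonation of the methyl ketone at CH3 and SN2 alkylation of the excess lithium enolate by the primary allylic bromide forms C8–C9 and installs the isopropyl ketone; the vinyl iodide is inert to the enolate at this temperature.

Step 6
Reactants: 12 (6E,11E)-12-iodo-2,6-dimethyl-10-methylidenedodeca-6,11-dien-3-one
Product: 14 (3E,8E)-2,2,9-trimethyl-5-methylidenecycloundeca-3,8-dien-1-one, via sodium enolate 13 (not isolated)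
Conditions: Pd2(dba)3 (5 mol %), t-Bu3P (12 mol %), NaOt-Bu (2.5 equiv), toluene, 60 °C; 12 added by syringe pump over 12 h (final 2 mM)
Reagents that add atoms: none
Why: Proposed new method: an 11-membered-ring Pd-catalysed ketone α-alkenylation, in which Pd(0) inserts into the (E)-dienyl C–I bond with retention, the tetrasubstituted sodium enolate 13 binds Pd, and C–C reductive elimination from the bulky-phosphine complex forges the quaternary C2–C3 ring bond (farnesane C11–C1, the cyclase 1,11-closure with the same polarity); closure through the CH2 enolate would need an (E,E)-cyclononadienone and is excluded by strain, the (E)-alkenyl-Pd cannot reach the 6,7-alkene, and slow addition at high dilution suppresses oligomers; closest known reaction type is the intramolecular Buchwald–Hartwig-type α-alkenylation/α-arylation of ketone enolates (5- to 7-membered rings) together with intermolecular α-vinylation of α-branched ketones to quaternary centres.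

Step 7
Reactants: 14 (3E,8E)-2,2,9-trimethyl-5-methylidenecycloundeca-3,8-dien-1-one
Product: 16 (1R,3E,8E)-2,2,9-trimethyl-5-methylidenecycloundeca-3,8-dien-1-ol, via catecholborate ester 15 (not isolated)
Conditions: (S)-Me-CBS (1.0 equiv), catecholborane (2.0 equiv), toluene, −78 → −40 °C; then MeOH, H2O
Reagents that add atoms: none
Why: Corey–Bakshi–Shibata reduction, in which the ketone binds the (S)-oxazaborolidine with the α-quaternary carbon as the large group and the CH2 side as the small group, so hydride delivery gives the (1R)-alcohol (same sense as pinacolone → R with the S catalyst), while catecholborane at low temperature leaves the alkenes alone.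

Step 8
Reactants: 16 (1R,3E,8E)-2,2,9-trimethyl-5-methylidenecycloundeca-3,8-dien-1-ol; 17 4-acetoxy-3-methoxybenzoic acid
Product: 19 (1R,3E,8E)-2,2,9-trimethyl-5-methylidenecycloundeca-3,8-dien-1-yl 4-hydroxy-3-methoxybenzoate (target), via acetyl-protected ester 18 (not isolated)
Conditions: 17 (1.5 equiv), DCC (1.6 equiv), DMAP (1.0 equiv), CH2Cl2, rt, 24 h; then pyrrolidine (5 equiv), rt, 30 min
Reagents that add atoms: none
Why: Steglich esterification acylates the hindered secondary alcohol with retention (the C–O bond at the stereocentre is not broken), and the phenolic acetate is then removed chemoselectively by aminolysis with pyrrolidine, which does not attack the hindered alkyl benzoate.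

**Compound list**
1 | 2-methylbut-1-en-3-yne | C=C(C)C#C | starting material
2 | prenyl bromide (1-bromo-3-methylbut-2-ene) | CC(C)=CCBr | starting material
3 | dimetalated enyne (acetylide Li, allyl K) | [Li]C#CC(=C)C[K] | intermediate
4 | lithium acetylide of 5 | [Li]C#CC(=C)CCC=C(C)C | intermediate
5 | 7-methyl-3-methylideneoct-6-en-1-yne | C#CC(=C)CCC=C(C)C | intermediate
6 | (E)-dienylzirconocene chloride | CC(C)=CCCC(=C)/C=C/[Zr](Cl)(C1C=CC=C1)C1C=CC=C1 | intermediate
7 | (1E)-1-iodo-7-methyl-3-methylideneocta-1,6-diene | CC(C)=CCCC(=C)/C=C/I | intermediate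
8 | (2E,7E)-8-iodo-2-methyl-6-methylideneocta-2,7-dien-1-ol | OC/C(C)=C/CCC(=C)/C=C/I | intermediate
9 | (1E,6E)-8-bromo-1-iodo-7-methyl-3-methylideneocta-1,6-diene | BrC/C(C)=C/CCC(=C)/C=C/I | intermediate
10 | 3-methylbutan-2-one | CC(=O)C(C)C | starting material
11 | lithium enolate of 10 (kinetic, CH2 side) | [Li]OC(=C)C(C)C | intermediate
12 | (6E,11E)-12-iodo-2,6-dimethyl-10-methylidenedodeca-6,11-dien-3-one | CC(C)C(=O)CC/C(C)=C/CCC(=C)/C=C/I | intermediate
13 | sodium enolate of 12 (tetrasubstituted) | CC(C)=C(O[Na])CC/C(C)=C/CCC(=C)/C=C/I | intermediate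
14 | (3E,8E)-2,2,9-trimethyl-5-methylidenecycloundeca-3,8-dien-1-one | C=C1/C=C/C(C)(C)C(=O)CC/C(C)=C/CC1 | intermediate
15 | catecholborate ester of 16 | C=C1/C=C/C(C)(C)[C@H](OB2Oc3ccccc3O2)CC/C(C)=C/CC1 | intermediate
16 | (1R,3E,8E)-2,2,9-trimethyl-5-methylidenecycloundeca-3,8-dien-1-ol | C=C1/C=C/C(C)(C)[C@H](O)CC/C(C)=C/CC1 | intermediate
17 | 4-acetoxy-3-methoxybenzoic acid | CC(=O)Oc1ccc(C(=O)O)cc1OC | starting material
18 | (1R,3E,8E)-2,2,9-trimethyl-5-methylidenecycloundeca-3,8-dien-1-yl 4-acetoxy-3-methoxybenzoate | C=C1/C=C/C(C)(C)[C@H](OC(=O)c2ccc(OC(C)=O)c(OC)c2)CC/C(C)=C/CC1 | intermediate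
19 | (1R,3E,8E)-2,2,9-trimethyl-5-methylidenecycloundeca-3,8-dien-1-yl 4-hydroxy-3-methoxybenzoate | C=C1/C=C/C(C)(C)[C@H](OC(=O)c2ccc(O)c(OC)c2)CC/C(C)=C/CC1 | target

**Step count:** 8 steps in total. Longest linear sequence: 8 steps (1/2 → 19); 10 and 17 are bought.

**Three steps most likely to fail, with fallbacks**

Step 6 (macrocyclic α-alkenylation). The fallback sets out from 7 and comes back at 14; it makes the quaternary C–alkenyl bond intermolecularly and closes the ring at another bond. Pd-catalysed α-alkenylation of isobutyronitrile with 7 (NaHMDS, Pd2(dba)3/t-Bu3P) gives (3E)-2,2,9-trimethyl-5-methylidenedeca-3,8-dienenitrile F1. MeLi followed by aqueous HCl gives (4E)-3,3,10-trimethyl-6-methylideneundeca-4,9-dien-2-one F2. SeO2/t-BuOOH gives (4E,9E)-11-hydroxy-3,3,10-trimethyl-6-methylideneundeca-4,9-dien-2-one F3, and CBr4/PPh3 gives (4E,9E)-11-bromo-3,3,10-trimethyl-6-methylideneundeca-4,9-dien-2-one F4. Intramolecular C-alkylation of the only possible enolate (LiHMDS, THF, high dilution) then closes the C10–C11 ring bond and gives 14.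

Step 7 (CBS reduction of a hindered macrocyclic ketone; ee and chemoselectivity). The fallback sets out from 14 and comes back at 16; it replaces asymmetric reduction by classical resolution. LiAlH4 gives racemic (3E,8E)-2,2,9-trimethyl-5-methylidenecycloundeca-3,8-dien-1-ol F5. Acylation with (1S)-(−)-camphanic chloride (DMAP, pyridine) gives two diastereomers that are separated by chromatography or crystallisation: (1R,3E,8E)-2,2,9-trimethyl-5-methylidenecycloundeca-3,8-dien-1-yl (1S,4R)-camphanate F6, which is kept, and (1S,3E,8E)-2,2,9-trimethyl-5-methylidenecycloundeca-3,8-dien-1-yl (1S,4R)-camphanate F7, which is discarded. KOH in MeOH–H2O on F6 returns 16.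

Step 5 (mono-alkylation of a kinetic methyl-ketone enolate; proton transfer and dialkylation). The fallback sets out from 9 and comes back at 12; it uses a soft β-keto ester nucleophile instead. C-alkylation of ethyl 4-methyl-3-oxopentanoate with 9 (K2CO3, acetone) gives ethyl (4E,9E)-10-iodo-4-methyl-8-methylidene-2-(2-methylpropanoyl)deca-4,9-dienoate F8. Saponification and decarboxylation (aq. NaOH, then H3O+, 50 °C) gives 12.

**Further compounds**
F1 | step 6 | (3E)-2,2,9-trimethyl-5-methylidenedeca-3,8-dienenitrile | N#CC(C)(C)/C=C/C(=C)CCC=C(C)C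
F2 | step 6 | (4E)-3,3,10-trimethyl-6-methylideneundeca-4,9-dien-2-one | CC(=O)C(C)(C)/C=C/C(=C)CCC=C(C)C
F3 | step 6 | (4E,9E)-11-hydroxy-3,3,10-trimethyl-6-methylideneundeca-4,9-dien-2-one | CC(=O)C(C)(C)/C=C/C(=C)CC/C=C(C)/CO
F4 | step 6 | (4E,9E)-11-bromo-3,3,10-trimethyl-6-methylideneundeca-4,9-dien-2-one | CC(=O)C(C)(C)/C=C/C(=C)CC/C=C(C)/CBr
F5 | step 7 | racemic (3E,8E)-2,2,9-trimethyl-5-methylidenecycloundeca-3,8-dien-1-ol | C=C1/C=C/C(C)(C)C(O)CC/C(C)=C/CC1
F6 | step 7 | (1R,3E,8E)-2,2,9-trimethyl-5-methylidenecycloundeca-3,8-dien-1-yl (1S,4R)-4,7,7-trimethyl-3-oxo-2-oxabicyclo[2.2.1]heptane-1-carboxylate | CC1(C)[C@@]2(C)CC[C@]1(C(=O)O[C@@H]3CC/C(C)=C/CCC(=C)/C=C/C3(C)C)OC2=O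
F7 | step 7 | (1S,3E,8E)-2,2,9-trimethyl-5-methylidenecycloundeca-3,8-dien-1-yl (1S,4R)-4,7,7-trimethyl-3-oxo-2-oxabicyclo[2.2.1]heptane-1-carboxylate | CC1(C)[C@@]2(C)CC[C@]1(C(=O)O[C@H]3CC/C(C)=C/CCC(=C)/C=C/C3(C)C)OC2=O
F8 | step 5 | ethyl (4E,9E)-10-iodo-4-methyl-8-methylidene-2-(2-methylpropanoyl)deca-4,9-dienoate | CCOC(=O)C(C/C(C)=C/CCC(=C)/C=C/I)C(=O)C(C)C
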